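Assumption: atom labels C1–C15 in the explanations follow the usual germacrane numbering of goyazensolide (C1 ketone, C3 furanone carbon on the ring oxygen, C6 lactone carbinol, C8 ester carbinol, C10 quaternary carbon), and in the two catalytic asymmetric additions the ligand enantiomer is the one that gives the configuration stated.

**Retrosynthetic overview**

1. Goyazensolide ⇐ C8 alcohol (methacrylation, then cleavage of the C15 tert-butyl ether) ⇐ bromobutenolide aldehyde by chromium-mediated Barbier closure of C7–C8; the ten-membered carbocycle is formed last and C7/C8 are set from C6.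
2. Bromobutenolide ⇐ ring-closing metathesis of a 2-(bromomethyl)acrylate ester of a vinyl carbinol; the lactone ring is formed second.
3. 3(2H)-Furanone ⇐ key step: gold-catalysed heterocyclisation of a 2-hydroxy-2-alkynyl ketone with a 1,2-methyl shift; the furanone is formed first and the carbinol configuration is carried over to quaternary C10.
4. Enyne ⇐ Sonogashira union of a Z-vinyl iodide (from acrolein and tert-butyl propargyl ether, C6 set by asymmetric alkynylation) with an alkynyl ketol.
5. Alkynyl ketol ⇐ biacetyl + ethynyltrimethylsilane (new rhodium-catalysed enantioselective alkynylation of a 1,2-diketone) + 2-methoxy-1,3-dioxolane (C8 as a masked aldehyde).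

**Route**

Step 1
Reactants: 1 butane-2,3-dione; 2 ethynyltrimethylsilane
Product: 3 (3R)-3-hydroxy-3-methyl-5-(trimethylsilyl)pent-4-yn-2-one
Conditions: Rh(Phebox-iPr)(OAc)2(H2O) (3 mol%; Phebox-iPr = 2,6-bis(4-isopropyl-4,5-dihydrooxazol-2-yl)phenyl), Et2O, 23 °C, 1 in excess
Reagents that add atoms: none
Why: Proposed new method: enantioselective mono-alkynylation of a symmetric 1,2-diketone at trivalent rhodium, in which acetate-assisted C–H metalation gives a rhodium alkynyl, biacetyl binds in the chiral pincer pocket as an O,O-chelate just as an α-keto ester does (the second acetyl group plays the part of the ester), insertion of one carbonyl face into the Rh–C bond sets the R tertiary carbinol and protonolysis by AcOH frees the product, which is α-quaternary and no longer a 1,2-dicarbonyl and so does not react twice; the closest known reaction type is the Rh–Phebox (or Zn(OTf)2/amino alcohol) catalysed alkynylation of α-keto esters.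

Step 2
Reactants: 3 (3R)-3-hydroxy-3-methyl-5-(trimethylsilyl)pent-4-yn-2-one; 4 2-methoxy-1,3-dioxolane
Product: 7 (3R)-1-(1,3-dioxolan-2-yl)-3-hydroxy-3-methylpent-4-yn-2-one, via tris-silyl enol ether 5 (not isolated), via silylated keto acetal 6 (not isolated)
Conditions: iPr2NEt (3.0 equiv), TMSOTf (3.3 equiv), CH2Cl2, −78 to 0 °C; then K2CO3, MeOH, 0 °C
Reagents that add atoms: none
Why: One-pot silyl enol ether formation and Mukaiyama-type addition to the 1,3-dioxolan-2-ylium ion released from the cyclic orthoformate (the methyl group is the only enolisable position), then methanolysis of the O- and C-silyl groups; the carbinol stereocentre is not touched.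

Step 3
Reactants: 8 3-(tert-butoxy)prop-1-yne; 9 prop-2-enal
Product: 11 (3S)-6-(tert-butoxy)hex-1-en-4-yn-3-ol, via methylzinc acetylide 10 (not isolated)
Conditions: Me2Zn, ProPhenol (10 mol%), Ph3PO (20 mol%), toluene, 0 °C; aq. NH4Cl
Reagents that add atoms: none
Why: Zinc–ProPhenol catalysed asymmetric alkynylation of an enal, in which the dinuclear zinc catalyst delivers the alkynyl group to one aldehyde face and so sets the S carbinol that becomes C6.

Step 4
Reactants: 11 (3S)-6-(tert-butoxy)hex-1-en-4-yn-3-ol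
Product: 13 (3S,4Z)-6-(tert-butoxy)-5-iodohexa-1,4-dien-3-ol, via cyclic alkenylalanate 12 (not isolated)
Conditions: NaAlH2(OCH2CH2OCH3)2, THF, 0 to 23 °C; EtOAc; then I2, −78 °C
Reagents that add atoms: iodine, [I][I]
Why: Hydroxyl-directed trans-hydroalumination (hydride to the alkyne carbon next to the carbinol, aluminium on the far carbon in a five-membered alkoxyalanate) and iodinolysis with retention give the Z vinyl iodide with iodine on C4 and cis to C6; the carbinol centre is untouched.

Step 5
Reactants: 13 (3S,4Z)-6-(tert-butoxy)-5-iodohexa-1,4-dien-3-ol; 7 (3R)-1-(1,3-dioxolan-2-yl)-3-hydroxy-3-methylpent-4-yn-2-one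
Product: 14 (3R,6E,8S)-6-(tert-butoxymethyl)-1-(1,3-dioxolan-2-yl)-3,8-dihydroxy-3-methyldeca-6,9-dien-4-yn-2-one
Conditions: Pd(PPh3)2Cl2 (5 mol%), CuI (10 mol%), Et3N, THF, 23 °C
Reagents that add atoms: none
Why: Sonogashira coupling of a vinyl iodide with a terminal alkyne goes with retention of the alkene geometry (alkyne cis to the carbinol carbon) and tolerates both free hydroxyl groups.

Step 6
Reactants: 14 (3R,6E,8S)-6-(tert-butoxymethyl)-1-(1,3-dioxolan-2-yl)-3,8-dihydroxy-3-methyldeca-6,9-dien-4-yn-2-one; 15 2-(bromomethyl)prop-2-enoic acid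
Product: 17 (3S,4E,8R)-5-(tert-butoxymethyl)-10-(1,3-dioxolan-2-yl)-8-hydroxy-8-methyl-9-oxodeca-1,4-dien-6-yn-3-yl 2-(bromomethyl)prop-2-enoate, via 2-(bromomethyl)acryloyl chloride 16 (not isolated)
Conditions: 15, (COCl)2, DMF (cat.), CH2Cl2, 0 °C; then 14, 2,6-lutidine, −30 °C
Reagents that add atoms: none
Why: Acylation of the secondary allylic alcohol by the acid chloride made in the flask; the tertiary propargylic hydroxyl is too hindered to react and the hindered pyridine base does not displace the allylic bromide.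

Step 7
Reactants: 17 (3S,4E,8R)-5-(tert-butoxymethyl)-10-(1,3-dioxolan-2-yl)-8-hydroxy-8-methyl-9-oxodeca-1,4-dien-6-yn-3-yl 2-(bromomethyl)prop-2-enoate
Product: 18 (3S,4Z)-6-(tert-butoxy)-5-[(5R)-5-(1,3-dioxolan-2-ylmethyl)-5-methyl-4-oxo-4,5-dihydrofuran-2-yl]hexa-1,4-dien-3-yl 2-(bromomethyl)prop-2-enoate
Conditions: AuCl3 (5 mol%), CH2Cl2, 23 °C
Reagents that add atoms: none
Why: Heterocyclisation/1,2-migration of a 2-hydroxy-2-alkynyl ketone: 5-endo-dig attack of the ketone oxygen on the gold-activated alkyne gives a cyclic oxocarbenium ion, a suprafacial α-ketol-type 1,2-methyl shift from the carbinol carbon to the cationic carbon then closes the 3(2H)-furanone, turns the carbinol into the C1 ketone and carries the R carbinol configuration over to quaternary C10 (R), and protodeauration frees the catalyst.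

Step 8
Reactants: 18 (3S,4Z)-6-(tert-butoxy)-5-[(5R)-5-(1,3-dioxolan-2-ylmethyl)-5-methyl-4-oxo-4,5-dihydrofuran-2-yl]hexa-1,4-dien-3-yl 2-(bromomethyl)prop-2-enoate
Product: 19 (5R)-3-(bromomethyl)-5-{(1Z)-3-(tert-butoxy)-2-[(5R)-5-(1,3-dioxolan-2-ylmethyl)-5-methyl-4-oxo-4,5-dihydrofuran-2-yl]prop-1-en-1-yl}furan-2(5H)-one
Conditions: second-generation Grubbs catalyst RuCl2(=CHPh)(PCy3)(H2IMes) (10 mol%), toluene (5 mM), 80 °C
Reagents that add atoms: none
Why: Ring-closing metathesis between the vinyl group and the 1,1-disubstituted acrylate gives the butenolide with its allylic bromide in place; no alkyne is left to divert the carbene and C6 is untouched (its descriptor changes from S to R only through the priority rules).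

Step 9
Reactants: 19 (5R)-3-(bromomethyl)-5-{(1Z)-3-(tert-butoxy)-2-[(5R)-5-(1,3-dioxolan-2-ylmethyl)-5-methyl-4-oxo-4,5-dihydrofuran-2-yl]prop-1-en-1-yl}furan-2(5H)-one
Product: 20 (5R)-3-(bromomethyl)-5-{(1Z)-3-(tert-butoxy)-2-[(5R)-5-methyl-4-oxo-5-(2-oxoethyl)-4,5-dihydrofuran-2-yl]prop-1-en-1-yl}furan-2(5H)-one
Conditions: 2 M aq. HCl, THF, 23 °C; crude aldehyde used at once
Reagents that add atoms: water, O
Why: Acid-catalysed acetal hydrolysis; the tert-butyl ether, the furanone and the allylic bromide survive dilute aqueous acid, and no base is present that could epimerise the butenolide C6–H or eliminate the β-oxygen of the aldehyde.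

Step 10
Reactants: 20 (5R)-3-(bromomethyl)-5-{(1Z)-3-(tert-butoxy)-2-[(5R)-5-methyl-4-oxo-5-(2-oxoethyl)-4,5-dihydrofuran-2-yl]prop-1-en-1-yl}furan-2(5H)-one
Product: 21 (6R,7R,8S,10R)-8-O-demethacryloyl-15-O-tert-butylgoyazensolide
Conditions: CrCl2 (10 equiv), THF/DMF (4:1), 2 mM, slow addition, 23 °C; H2O
Reagents that add atoms: none
Why: Intramolecular Nozaki–Hiyama (Barbier-type) allylation: chromium sits on the exocyclic CH2 and the C–C bond forms at the ring carbon C7 through a chair transition state, anti to the C6 side chain (trans-lactone) and with the aldehyde chain equatorial (anti C7/C8), which closes the ten-membered ring, restores the exocyclic methylene and sets 7R and 8S.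

Step 11
Reactants: 21 (6R,7R,8S,10R)-8-O-demethacryloyl-15-O-tert-butylgoyazensolide; 22 2-methylprop-2-enoyl chloride
Product: 23 15-O-tert-butylgoyazensolide
Conditions: Et3N, DMAP (10 mol%), CH2Cl2, 0 °C
Reagents that add atoms: none
Why: DMAP-catalysed acylation of the secondary alcohol by the acid chloride, with retention at C8.

Step 12
Reactants: 23 15-O-tert-butylgoyazensolide
Product: 24 goyazensolide
Conditions: CF3CO2H/CH2Cl2 (1:4), 0 to 23 °C; aq. NaHCO3
Reagents that add atoms: none
Why: Acidolysis of the tert-butyl ether with loss of 2-methylpropene; the esters, the lactone and the furanone are acid-stable, and the C10–O bond cannot ionise because the cation would sit next to the ketone.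

**Compound list**

1 | butane-2,3-dione (biacetyl) | CC(=O)C(C)=O | starting material
2 | ethynyltrimethylsilane | C#C[Si](C)(C)C | starting material
3 | (3R)-3-hydroxy-3-methyl-5-(trimethylsilyl)pent-4-yn-2-one | C[C@@](O)(C#C[Si](C)(C)C)C(C)=O | intermediate
4 | 2-methoxy-1,3-dioxolane | COC1OCCO1 | starting material
5 | (3R)-3-methyl-2,3-bis(trimethylsilyloxy)-5-(trimethylsilyl)pent-1-en-4-yne (tris-silyl enol ether) | C[C@@](O[Si](C)(C)C)(C#C[Si](C)(C)C)C(=C)O[Si](C)(C)C | intermediate
6 | (3R)-1-(1,3-dioxolan-2-yl)-3-methyl-5-(trimethylsilyl)-3-(trimethylsilyloxy)pent-4-yn-2-one (silylated keto acetal) | C[C@@](O[Si](C)(C)C)(C#C[Si](C)(C)C)C(=O)CC1OCCO1 | intermediate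
7 | (3R)-1-(1,3-dioxolan-2-yl)-3-hydroxy-3-methylpent-4-yn-2-one | C[C@@](O)(C#C)C(=O)CC1OCCO1 | intermediate
8 | 3-(tert-butoxy)prop-1-yne (tert-butyl propargyl ether) | C#CCOC(C)(C)C | starting material
9 | prop-2-enal (acrolein) | C=CC=O | starting material
10 | methyl[3-(tert-butoxy)prop-1-yn-1-yl]zinc (methylzinc acetylide) | C[Zn]C#CCOC(C)(C)C | intermediate
11 | (3S)-6-(tert-butoxy)hex-1-en-4-yn-3-ol | C=C[C@H](O)C#CCOC(C)(C)C | intermediate
12 | sodium (5S)-3-(tert-butoxymethyl)-5-ethenyl-2,2-bis(2-methoxyethoxy)-2,5-dihydro-1,2-oxaluminol-2-uide (cyclic alkenylalanate) | [Na+].C=C[C@H]1C=C(COC(C)(C)C)[Al-](OCCOC)(OCCOC)O1 | intermediate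
13 | (3S,4Z)-6-(tert-butoxy)-5-iodohexa-1,4-dien-3-ol | C=C[C@H](O)/C=C(\I)COC(C)(C)C | intermediate
14 | (3R,6E,8S)-6-(tert-butoxymethyl)-1-(1,3-dioxolan-2-yl)-3,8-dihydroxy-3-methyldeca-6,9-dien-4-yn-2-one (alkyne and C8 carbinol carbon cis on the C6=C7 bond) | C=C[C@H](O)/C=C(COC(C)(C)C)\C#C[C@@](C)(O)C(=O)CC1OCCO1 | intermediate
15 | 2-(bromomethyl)prop-2-enoic acid | C=C(CBr)C(=O)O | starting material
16 | 2-(bromomethyl)prop-2-enoyl chloride | C=C(CBr)C(=O)Cl | intermediate
17 | (3S,4E,8R)-5-(tert-butoxymethyl)-10-(1,3-dioxolan-2-yl)-8-hydroxy-8-methyl-9-oxodeca-1,4-dien-6-yn-3-yl 2-(bromomethyl)prop-2-enoate | C=C[C@H](OC(=O)C(=C)CBr)/C=C(COC(C)(C)C)\C#C[C@@](C)(O)C(=O)CC1OCCO1 | intermediate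
18 | (3S,4Z)-6-(tert-butoxy)-5-[(5R)-5-(1,3-dioxolan-2-ylmethyl)-5-methyl-4-oxo-4,5-dihydrofuran-2-yl]hexa-1,4-dien-3-yl 2-(bromomethyl)prop-2-enoate | C=C[C@H](OC(=O)C(=C)CBr)/C=C(COC(C)(C)C)\C1=CC(=O)[C@@](C)(CC2OCCO2)O1 | intermediate
19 | (5R)-3-(bromomethyl)-5-{(1Z)-3-(tert-butoxy)-2-[(5R)-5-(1,3-dioxolan-2-ylmethyl)-5-methyl-4-oxo-4,5-dihydrofuran-2-yl]prop-1-en-1-yl}furan-2(5H)-one | O=C1O[C@H](/C=C(COC(C)(C)C)\C2=CC(=O)[C@@](C)(CC3OCCO3)O2)C=C1CBr | intermediate
20 | (5R)-3-(bromomethyl)-5-{(1Z)-3-(tert-butoxy)-2-[(5R)-5-methyl-4-oxo-5-(2-oxoethyl)-4,5-dihydrofuran-2-yl]prop-1-en-1-yl}furan-2(5H)-one | O=C1O[C@H](/C=C(COC(C)(C)C)\C2=CC(=O)[C@@](C)(CC=O)O2)C=C1CBr | intermediate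
21 | (6R,7R,8S,10R)-8-O-demethacryloyl-15-O-tert-butylgoyazensolide (goyazensolide skeleton with free C8–OH and C15–O-tert-butyl) | O[C@H]1C[C@@]2(C)OC(=CC2=O)/C(COC(C)(C)C)=C\[C@H]2OC(=O)C(=C)[C@H]12 | intermediate
22 | 2-methylprop-2-enoyl chloride (methacryloyl chloride) | C=C(C)C(=O)Cl | starting material
23 | 15-O-tert-butylgoyazensolide | C=C(C)C(=O)O[C@H]1C[C@@]2(C)OC(=CC2=O)/C(COC(C)(C)C)=C\[C@H]2OC(=O)C(=C)[C@H]12 | intermediate
24 | goyazensolide (6R,7R,8S,10R) | C=C(C)C(=O)O[C@H]1C[C@@]2(C)OC(=CC2=O)/C(CO)=C\[C@H]2OC(=O)C(=C)[C@H]12 | target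

**Step count and risks**

Total: 12 steps. Longest linear sequence: 10 steps (steps 3–12; the branch through steps 1 and 2 is equally long).

The three steps most likely to fail are steps 1, 7 and 10.

Step 1 is the proposed new reaction. A simple 1,2-diketone has not been shown in this alkynylation, and biacetyl may give low selectivity or self-condense. The fallback uses known chemistry, sets out from 2 and rejoins the route at 7, replacing steps 1 and 2. Bought methyl pyruvate (CC(=O)C(=O)OC) is alkynylated with 2 under the same rhodium catalyst, here on its established α-keto ester substrate class, to give methyl (2R)-2-hydroxy-2-methyl-4-(trimethylsilyl)but-3-ynoate F1. In one flask MeNHOMe·HCl/iPrMgCl converts it into the Weinreb amide (2R)-2-hydroxy-N-methoxy-N,2-dimethyl-4-(trimethylsilyl)but-3-ynamide F2. Bought (1,3-dioxolan-2-ylmethyl)magnesium bromide (Br[Mg]CC1OCCO1) then adds once to give (3R)-1-(1,3-dioxolan-2-yl)-3-hydroxy-3-methyl-5-(trimethylsilyl)pent-4-yn-2-one F3. K2CO3/MeOH removes the silyl group and gives 7.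

Step 7 is at risk because 17 also carries a vinyl group and a doubly allylic ester. Both can compete for the gold-activated alkyne, by enyne cycloisomerisation or by acyloxy shift, before the ketone oxygen closes the furanone. The fallback sets out from 17 and changes the order of ring formation. Ring-closing metathesis with RuCl2(=CHPh)(PCy3)(H2IMes) is run first and gives (5R)-3-(bromomethyl)-5-[(1E,5R)-2-(tert-butoxymethyl)-7-(1,3-dioxolan-2-yl)-5-hydroxy-5-methyl-6-oxohept-1-en-3-yn-1-yl]furan-2(5H)-one F4. This compound has no vinyl group and its C6 oxygen is a lactone oxygen. AuCl3 then effects the cyclisation and 1,2-methyl shift, and the route is rejoined at 19. The price is a possible ene–yne metathesis, against which only the steric shielding of the fully substituted alkyne stands.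

Step 10 closes a furanone-bridged ten-membered ring. The sense at C8 rests on a chair transition state that the forming ring may not allow. The fallback sets out from 20 and rejoins at 23. If the closure gives mainly the C8 epimer (6R,7R,8R,10R)-8-O-demethacryloyl-15-O-tert-butylgoyazensolide F5, Mitsunobu esterification with methacrylic acid (PPh3, DIAD) inverts C8 and installs the ester in one operation, which makes step 11 unnecessary.

**Further compounds**

F1 | step 1 | methyl (2R)-2-hydroxy-2-methyl-4-(trimethylsilyl)but-3-ynoate | C[C@@](O)(C#C[Si](C)(C)C)C(=O)OC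
F2 | step 1 | (2R)-2-hydroxy-N-methoxy-N,2-dimethyl-4-(trimethylsilyl)but-3-ynamide | C[C@@](O)(C#C[Si](C)(C)C)C(=O)N(C)OC
F3 | step 1 | (3R)-1-(1,3-dioxolan-2-yl)-3-hydroxy-3-methyl-5-(trimethylsilyl)pent-4-yn-2-one | C[C@@](O)(C#C[Si](C)(C)C)C(=O)CC1OCCO1
F4 | step 7 | (5R)-3-(bromomethyl)-5-[(1E,5R)-2-(tert-butoxymethyl)-7-(1,3-dioxolan-2-yl)-5-hydroxy-5-methyl-6-oxohept-1-en-3-yn-1-yl]furan-2(5H)-one | O=C1O[C@H](/C=C(COC(C)(C)C)\C#C[C@@](C)(O)C(=O)CC2OCCO2)C=C1CBr
F5 | step 10 | (6R,7R,8R,10R)-8-O-demethacryloyl-15-O-tert-butylgoyazensolide (C8 epimer of 21) | O[C@@H]1C[C@@]2(C)OC(=CC2=O)/C(COC(C)(C)C)=C\[C@H]2OC(=O)C(=C)[C@H]12
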